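The constants were drawn at random within sensible limits; what happens was integrated by code.

The substrate swaps hands as it reacts.

the same everywhere: left-handed substrate 0.48 M; reagent 1.92 M; catalyst 0.48 mM; right-handed substrate 0.48 M; time 6.0 min
- cedar: temperature −5 °C
- alder: temperature 25 °C
- ash: temperature 10 °C

    reagent + catalyst + left-handed substrate → catalyst + left-handed product (k1 = 99 /M²/s, Ea1 = 36.0 kJ/mol)
    reagent + catalyst + right-handed substrate → catalyst + right-handed product (k2 = 9.5 /M²/s, Ea2 = 44.0 kJ/mol)
    left-handed substrate ⇌ right-handed substrate (k3 = 0.18 /s, Ea3 = 66.0 kJ/mol)
    catalyst ⇌ dormant form (K4 = 1.7, k4 = 0.0066 /s, Ea4 = 87.0 kJ/mol, ΔH4 = −17.0 kJ/mol)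
    (constants at 25 °C)

- the flask with the highest excess of left-handed product over right-handed product ("all alike" if they lie within 1.5 percentage points) (cedar / alder / ash / all alike)
- excess of left-handed product over right-handed product at the end, cedar
- excess of left-handed product over right-handed product at the end, alder
- excess of left-handed product over right-handed product at the end, ash

- catalyst is single-handed; left-handed substrate and right-handed substrate are mirror images of each other, charged as a racemate, each of them at the stated concentration
- the list of constants is for 25 °C, to be carried to other temperatures by the activation energies and enthalpies
- an excess is the difference of the two amounts in percent of their sum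
- an excess is below zero if the other one leads

1. My bench rule for this dynamic kinetic resolution: if racemisation is quick, the substrates stay level, and the product ratio equals the selectivity factor, the ratio of the two catalysed constants. At the listed temperature, which is alder's, that factor is 10.4, so the rule promises an excess of 82.5%.

2. The border comes from one ratio, g: the gap between the two catalysed constants, times reagent, times catalyst, over the racemisation constant. Reagent and catalyst make each drain pseudo-first-order, while racemisation refills the faster-draining left-handed substrate.

3. Once both substrates fall at the same relative pace, the ratio of left-handed to right-handed substrate, ρ, obeys this: ρ minus its reciprocal equals minus g. The product ratio is then the selectivity factor times ρ. The bench rule holds while g is well below 1.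

4. For alder I take reagent at half conversion, 1.44 M, and catalyst at its charge. That overstates g once dormant form appears, since that exchange has a relaxation half-life of 1.10 min. So g is 0.344, below 1, and ρ is 0.843, the held ratio. Alder's excess comes to 79.6%.

5. For cedar, the activation energies raise the selectivity factor to 15.0. But g climbs to 1.37, so ρ drops to 0.526 and the excess is 77.5%. The substrates start level, so the first product is richer than ρ says, and I treat this figure as low. Cold raises selectivity and lowers ρ, and the two nearly cancel. The gap is 2.1 percentage points beside a margin of 1.5 points, before that correction. I leave ash unreckoned, and on that correction to cedar I lean to all alike, a close call.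

6. The forecast gives all alike, with 80.5%, 79.7% and 79.3% for cedar, alder and ash: “so all three land near 80% and within about the 1.5-point margin”.

7. The flasks give all alike: 80.7%, 80.3% and 81.1% for cedar, alder and ash, a span of 0.80 points. In alder, dormant form reaches 61.5% of the catalyst by the end, yet that conversion barely moves the excess. The held ratio can be tried on alder at 3.00 min: with reagent at 51.5% and catalyst at 46.6% of their charges, g is 0.110 and ρ is 0.947. The substrates there read 0.946.

8. A neighbour flask is alder with 0.0019 M of catalyst. There g becomes 1.36, the held ratio 0.529, and the reckoned excess 69.3%. The flask gives 74.0%.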